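## Retrosynthetic overview

1. The C3 ketone comes from an allylic alcohol; the ten-membered ring is closed last, at C3–C4, by an intramolecular Nozaki–Hiyama–Kishi coupling of an iodo-aldehyde.
2. The open chain comes from a late chromium-mediated Barbier union (C6–C7) of a bromobutenolide (fragment B: C1–C3, C7–C14) with an α-angeloyloxy iodo-aldehyde (fragment A: C4–C6, C15, ester); this sets C6 and C7.
3. Fragment B: butenolide by esterification and ring-closing metathesis, C1/C10 epoxide by Shi epoxidation, C8 from (R)-epichlorohydrin, E-olefin by hydrozirconation of pent-3-yn-1-ol.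
4. Fragment A: aldehyde by glycol cleavage; C5 and the angelate by titanium-mediated opening of a Sharpless epoxy alcohol with angelic acid; iodo-dienol from epichlorohydrin and acetylide.
5. Ring order: oxirane, then butenolide (which becomes the α-methylene lactone in the coupling), then the ten-membered carbocycle.

Assumption: germacrane numbering is used for positions (C1–C10 ring, C11–C13 lactone carbons, C14 methyl, C15 exocyclic methylene), and the six starting materials are taken as commercial.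

## Route

### Fragment A

Step 1
Reactants: 1 rac-2-(chloromethyl)oxirane; 2 sodium acetylide
Product: 4 (2E)-pent-2-en-4-yn-1-ol, via 2-(prop-2-yn-1-yl)oxirane 3 (not isolated)
Conditions: NaC≡CH (2.2 equiv), liq. NH3, −33 °C; then H2O
Reagents that add atoms: none
Why: Acetylide opens the epoxide at CH2, the alkoxide closes to epoxide 3 with loss of chloride, and the second equivalent of acetylide removes a propargylic proton so that eliminative epoxide opening gives the conjugated E-enynol (epoxide opening/isomerisation cascade).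

Step 2
Reactants: 4 (2E)-pent-2-en-4-yn-1-ol
Product: 5 tert-butyl(dimethyl){[(2E)-pent-2-en-4-yn-1-yl]oxy}silane
Conditions: TBSCl, imidazole, CH2Cl2, 0 °C to rt
Reagents that add atoms: tert-butyldimethylsilyl chloride, CC(C)(C)[Si](C)(C)Cl
Why: Silyl ether formation masks the hydroxyl against the Lewis-acidic haloborane of the next step.

Step 3
Reactants: 5 tert-butyl(dimethyl){[(2E)-pent-2-en-4-yn-1-yl]oxy}silane
Product: 7 tert-butyl{[(2E)-4-iodopenta-2,4-dien-1-yl]oxy}dimethylsilane, via iodoalkenylborane adduct 6 (not isolated)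
Conditions: B-iodo-9-BBN (1.1 equiv), pentane, −20 to 0 °C; then AcOH, 0 °C
Reagents that add atoms: B-iodo-9-borabicyclo[3.3.1]nonane, IB1C2CCCC1CCC2
Why: Syn haloboration of the terminal alkyne places iodine on the internal carbon (Markovnikov), and protonolysis of the C–B bond with retention gives the 2-iodo-1-alkene needed for the later Nozaki–Hiyama–Kishi reaction.

Step 4
Reactants: 7 tert-butyl{[(2E)-4-iodopenta-2,4-dien-1-yl]oxy}dimethylsilane
Product: 8 (2E)-4-iodopenta-2,4-dien-1-ol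
Conditions: AcOH–THF–H2O (3:1:1), rt
Reagents that add atoms: none
Why: Mild acid hydrolysis of the primary silyl ether frees the allylic alcohol required for the titanium-directed epoxidation.

Step 5
Reactants: 8 (2E)-4-iodopenta-2,4-dien-1-ol
Product: 9 [(2R,3S)-3-(1-iodoethenyl)oxiran-2-yl]methanol
Conditions: Ti(OiPr)4 (10 mol%), D-(−)-diisopropyl tartrate (12 mol%), t-BuOOH, 4 Å MS, CH2Cl2, −20 °C
Reagents that add atoms: tert-butyl hydroperoxide, CC(C)(C)OO
Why: Katsuki–Sharpless asymmetric epoxidation of the E-allylic alcohol with D-(−)-tartrate gives the enantiomer of the epoxide obtained with L-(+)-tartrate (2R here, with 3S only because the iodovinyl group outranks C2), while the electron-poor iodo-olefin is left alone.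

Step 6
Reactants: 9 [(2R,3S)-3-(1-iodoethenyl)oxiran-2-yl]methanol; 10 (2Z)-2-methylbut-2-enoic acid (angelic acid)
Product: 11 (2R,3R)-1,2-dihydroxy-4-iodopent-4-en-3-yl (2Z)-2-methylbut-2-enoate
Conditions: Ti(OiPr)4 (1.5 equiv), CH2Cl2, rt
Reagents that add atoms: none
Why: Titanium-mediated opening of the 2,3-epoxy alcohol by the carboxylic acid occurs at C3 (also the allylic position) with inversion, which sets the C5 stereocentre of the target and installs the angelate without acylation conditions that isomerise it to the tiglate.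

Step 7
Reactants: 11 (2R,3R)-1,2-dihydroxy-4-iodopent-4-en-3-yl (2Z)-2-methylbut-2-enoate
Product: 12 (2R)-3-iodo-1-oxobut-3-en-2-yl (2Z)-2-methylbut-2-enoate
Conditions: NaIO4 on silica gel, CH2Cl2, rt; filtered and used at once
Reagents that add atoms: none
Why: Malaprade glycol cleavage under neutral, essentially anhydrous conditions gives the sensitive α-acyloxy aldehyde without touching its stereocentre.

### Fragment B

Step 8
Reactants: 13 pent-3-yn-1-ol
Product: 14 1-methoxy-4-[(pent-3-yn-1-yloxy)methyl]benzene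
Conditions: NaH, 4-methoxybenzyl chloride, Bu4NI (cat.), THF–DMF, 0 °C to rt
Reagents that add atoms: 4-methoxybenzyl chloride, COc1ccc(CCl)cc1
Why: Williamson etherification gives a PMB ether that survives organometallic, oxidative and metathesis steps and is later removed under neutral conditions.

Step 9
Reactants: 14 1-methoxy-4-[(pent-3-yn-1-yloxy)methyl]benzene
Product: 16 1-({[(3E)-4-iodopent-3-en-1-yl]oxy}methyl)-4-methoxybenzene, via alkenylzirconocene chloride 15 (not isolated)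
Conditions: Cp2Zr(H)Cl (1.5 equiv), THF, rt to 45 °C; then I2, 0 °C
Reagents that add atoms: iodine, II
Why: Schwartz hydrozirconation is a syn addition that, after equilibration with excess reagent, places zirconium on the less hindered methyl-bearing carbon, and iodinolysis with retention gives the E-alkenyl iodide that fixes the E-C1=C10 geometry.

Step 10
Reactants: 16 1-({[(3E)-4-iodopent-3-en-1-yl]oxy}methyl)-4-methoxybenzene; 17 (2R)-2-(chloromethyl)oxirane
Product: 19 (2R,4E)-1-chloro-7-[(4-methoxyphenyl)methoxy]-4-methylhept-4-en-2-ol, via alkenyllithium 18 (not isolated)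
Conditions: t-BuLi (2.1 equiv), Et2O, −78 °C; then 17, BF3·OEt2, −78 °C; aq. work-up
Reagents that add atoms: none
Why: Iodine–lithium exchange proceeds with retention of olefin geometry, and the BF3-assisted SN2 opening occurs at the unsubstituted epoxide carbon, so the C8 stereocentre is taken unchanged from (R)-epichlorohydrin.

Step 11
Reactants: 19 (2R,4E)-1-chloro-7-[(4-methoxyphenyl)methoxy]-4-methylhept-4-en-2-ol
Product: 21 (3R,5E)-8-[(4-methoxyphenyl)methoxy]-5-methylocta-1,5-dien-3-ol, via terminal epoxide 20 (not isolated)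
Conditions: Me3S+ I− (4 equiv), n-BuLi (3.8 equiv), THF, −10 °C to rt
Reagents that add atoms: trimethylsulfonium iodide, C[S+](C)C.[I-]
Why: Base closes the chlorohydrin to epoxide 20, dimethylsulfonium methylide opens it at CH2, and a further equivalent of ylide triggers elimination of dimethyl sulfide (one-carbon epoxide-to-allylic-alcohol homologation) without touching the carbinol centre.

Step 12
Reactants: 21 (3R,5E)-8-[(4-methoxyphenyl)methoxy]-5-methylocta-1,5-dien-3-ol
Product: 22 (2R)-1-[(2R,3R)-3-{2-[(4-methoxyphenyl)methoxy]ethyl}-2-methyloxiran-2-yl]but-3-en-2-ol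
Conditions: D-fructose-derived Shi ketone (0.3 equiv), Oxone (2KHSO5·KHSO4·K2SO4), K2CO3, Bu4NHSO4 (cat.), MeCN–CH2(OMe)2/aq. Na2B4O7–Na2EDTA buffer, 0 °C
Reagents that add atoms: potassium peroxymonosulfate (active component of Oxone), [K+].[O-]S(=O)(=O)OO
Why: Shi asymmetric epoxidation through the spiro transition state of the D-fructose-derived dioxirane gives the (R,R)-epoxide of an E-trisubstituted olefin, so C1 and C10 are set under reagent control on an unbiased acyclic substrate while the monosubstituted vinyl group does not react.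

Step 13
Reactants: 22 (2R)-1-[(2R,3R)-3-{2-[(4-methoxyphenyl)methoxy]ethyl}-2-methyloxiran-2-yl]but-3-en-2-ol; 23 2-(bromomethyl)prop-2-enoic acid
Product: 24 (2R)-1-[(2R,3R)-3-{2-[(4-methoxyphenyl)methoxy]ethyl}-2-methyloxiran-2-yl]but-3-en-2-yl 2-(bromomethyl)prop-2-enoate
Conditions: N,N'-diisopropylcarbodiimide, DMAP (5 mol%), CH2Cl2, 0 °C
Reagents that add atoms: none
Why: Steglich esterification acylates the secondary allylic alcohol under neutral conditions that leave the epoxide and the allylic bromide intact.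

Step 14
Reactants: 24 (2R)-1-[(2R,3R)-3-{2-[(4-methoxyphenyl)methoxy]ethyl}-2-methyloxiran-2-yl]but-3-en-2-yl 2-(bromomethyl)prop-2-enoate
Product: 25 (5R)-3-(bromomethyl)-5-{[(2R,3R)-3-{2-[(4-methoxyphenyl)methoxy]ethyl}-2-methyloxiran-2-yl]methyl}furan-2(5H)-one
Conditions: second-generation Grubbs catalyst (H2IMes)(PCy3)Cl2Ru=CHPh (5 mol%), CH2Cl2 (5 mM), 40 °C
Reagents that add atoms: none
Why: Ring-closing metathesis between the vinyl group and the 1,1-disubstituted acrylate forms the five-membered butenolide with loss of ethene, the trisubstituted ring olefin being within reach of the N-heterocyclic carbene catalyst.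

### Coupling and endgame

Step 15
Reactants: 25 (5R)-3-(bromomethyl)-5-{[(2R,3R)-3-{2-[(4-methoxyphenyl)methoxy]ethyl}-2-methyloxiran-2-yl]methyl}furan-2(5H)-one; 12 (2R)-3-iodo-1-oxobut-3-en-2-yl (2Z)-2-methylbut-2-enoate
Product: 27 (1R,2R)-1-hydroxy-3-iodo-1-[(2R,3R)-2-{[(2R,3R)-3-{2-[(4-methoxyphenyl)methoxy]ethyl}-2-methyloxiran-2-yl]methyl}-4-methylidene-5-oxooxolan-3-yl]but-3-en-2-yl (2Z)-2-methylbut-2-enoate, via allylchromium species 26 (not isolated)
Conditions: CrCl2 (4 equiv, nickel-free), THF, 0 °C to rt; aq. work-up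
Reagents that add atoms: none
Why: In this Nozaki–Hiyama-type Barbier allylation the allylchromium species attacks the aldehyde through its γ-carbon (C7) on the butenolide face anti to the C8 side chain (7,8-trans lactone) in a chair Zimmerman–Traxler transition state with the aldehyde residue equatorial, and this approach coincides with polar Felkin–Anh attack anti to the α-acyloxy group (5,6-anti), so the matched control elements set C6 (R) and C7 (R) while the alkenyl iodide is inert to divalent chromium without nickel.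

Step 16
Reactants: 27 (1R,2R)-1-hydroxy-3-iodo-1-[(2R,3R)-2-{[(2R,3R)-3-{2-[(4-methoxyphenyl)methoxy]ethyl}-2-methyloxiran-2-yl]methyl}-4-methylidene-5-oxooxolan-3-yl]but-3-en-2-yl (2Z)-2-methylbut-2-enoate
Product: 28 (1R,2R)-1-hydroxy-1-[(2R,3R)-2-{[(2R,3R)-3-(2-hydroxyethyl)-2-methyloxiran-2-yl]methyl}-4-methylidene-5-oxooxolan-3-yl]-3-iodobut-3-en-2-yl (2Z)-2-methylbut-2-enoate
Conditions: DDQ (1.3 equiv), CH2Cl2–pH 7 phosphate buffer (10:1), 0 °C to rt
Reagents that add atoms: none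
Why: Oxidative cleavage of the electron-rich PMB ether is neutral, so the epoxide, the angelate next to a free hydroxyl and the α-methylene lactone are not exposed to acid, base or fluoride.

Step 17
Reactants: 28 (1R,2R)-1-hydroxy-1-[(2R,3R)-2-{[(2R,3R)-3-(2-hydroxyethyl)-2-methyloxiran-2-yl]methyl}-4-methylidene-5-oxooxolan-3-yl]-3-iodobut-3-en-2-yl (2Z)-2-methylbut-2-enoate
Product: 29 (1R,2R)-1-hydroxy-3-iodo-1-[(2R,3R)-2-{[(2R,3R)-2-methyl-3-(2-oxoethyl)oxiran-2-yl]methyl}-4-methylidene-5-oxooxolan-3-yl]but-3-en-2-yl (2Z)-2-methylbut-2-enoate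
Conditions: TEMPO (10 mol%), PhI(OAc)2 (1.2 equiv), CH2Cl2, rt; used crude
Reagents that add atoms: none
Why: The oxoammonium (TEMPO/PhI(OAc)2) oxidation is selective for the primary alcohol over the hindered secondary C6 hydroxyl and stops at the aldehyde.

Step 18
Reactants: 29 (1R,2R)-1-hydroxy-3-iodo-1-[(2R,3R)-2-{[(2R,3R)-2-methyl-3-(2-oxoethyl)oxiran-2-yl]methyl}-4-methylidene-5-oxooxolan-3-yl]but-3-en-2-yl (2Z)-2-methylbut-2-enoate
Product: 31 (1R,5S,6R,7R,8R,10R)-1,10-epoxy-3,6-dihydroxy-5-[(2Z)-2-methylbut-2-enoyloxy]germacra-4(15),11(13)-dien-12,8-olide (C-3 epimers), via alkenylchromium species 30 (not isolated)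
Conditions: CrCl2 (10 equiv), NiCl2 (0.1 equiv), DMSO, rt, 29 added by syringe pump to 2 mM; aq. work-up
Reagents that add atoms: none
Why: In this Nozaki–Hiyama–Kishi coupling nickel-catalysed insertion into the C–I bond and transmetalation to chromium give an alkenylchromium that adds to the tethered aldehyde under high dilution to close the ten-membered ring, and the new C3 carbinol centre may form as a mixture because it is oxidised in the next step.

Step 19
Reactants: 31 (1R,5S,6R,7R,8R,10R)-1,10-epoxy-3,6-dihydroxy-5-[(2Z)-2-methylbut-2-enoyloxy]germacra-4(15),11(13)-dien-12,8-olide (C-3 epimers)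
Product: 32 (1R,5S,6R,7R,8R,10R)-1,10-epoxy-6-hydroxy-5-[(2Z)-2-methylbut-2-enoyloxy]-3-oxogermacra-4(15),11(13)-dien-12,8-olide
Conditions: activated MnO2 (20 equiv), CH2Cl2, rt
Reagents that add atoms: none
Why: Manganese dioxide oxidises only the allylic C3 alcohol (both epimers converge on the enone) and leaves the non-allylic C6 hydroxyl, the epoxide and the esters untouched under neutral conditions.

## Compound list

1 | rac-2-(chloromethyl)oxirane (epichlorohydrin) | ClCC1CO1 | starting material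
2 | sodium acetylide | [Na+].[C-]#C | starting material
3 | 2-(prop-2-yn-1-yl)oxirane (racemic) | C#CCC1CO1 | intermediate
4 | (2E)-pent-2-en-4-yn-1-ol | OC/C=C/C#C | intermediate
5 | tert-butyl(dimethyl){[(2E)-pent-2-en-4-yn-1-yl]oxy}silane | CC(C)(C)[Si](C)(C)OC/C=C/C#C | intermediate
6 | 9-[(1Z,3E)-5-{[tert-butyl(dimethyl)silyl]oxy}-2-iodopenta-1,3-dien-1-yl]-9-borabicyclo[3.3.1]nonane | CC(C)(C)[Si](C)(C)OC/C=C/C(/I)=C/B1C2CCCC1CCC2 | intermediate
7 | tert-butyl{[(2E)-4-iodopenta-2,4-dien-1-yl]oxy}dimethylsilane | CC(C)(C)[Si](C)(C)OC/C=C/C(I)=C | intermediate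
8 | (2E)-4-iodopenta-2,4-dien-1-ol | OC/C=C/C(I)=C | intermediate
9 | [(2R,3S)-3-(1-iodoethenyl)oxiran-2-yl]methanol | OC[C@H]1O[C@@H]1C(I)=C | intermediate
10 | (2Z)-2-methylbut-2-enoic acid (angelic acid) | C/C=C(/C)C(=O)O | starting material
11 | (2R,3R)-1,2-dihydroxy-4-iodopent-4-en-3-yl (2Z)-2-methylbut-2-enoate | C=C(I)[C@H](OC(=O)/C(C)=C\C)[C@H](O)CO | intermediate
12 | (2R)-3-iodo-1-oxobut-3-en-2-yl (2Z)-2-methylbut-2-enoate | C=C(I)[C@H](OC(=O)/C(C)=C\C)C=O | intermediate
13 | pent-3-yn-1-ol | CC#CCCO | starting material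
14 | 1-methoxy-4-[(pent-3-yn-1-yloxy)methyl]benzene | CC#CCCOCc1ccc(OC)cc1 | intermediate
15 | chlorobis(cyclopentadienyl){(2E)-5-[(4-methoxyphenyl)methoxy]pent-2-en-2-yl}zirconium | C/C(=C\CCOCc1ccc(OC)cc1)[Zr](Cl)(C1C=CC=C1)C1C=CC=C1 | intermediate
16 | 1-({[(3E)-4-iodopent-3-en-1-yl]oxy}methyl)-4-methoxybenzene | C/C(I)=C\CCOCc1ccc(OC)cc1 | intermediate
17 | (2R)-2-(chloromethyl)oxirane ((R)-epichlorohydrin) | ClC[C@H]1CO1 | starting material
18 | {(2Z)-5-[(4-methoxyphenyl)methoxy]pent-2-en-2-yl}lithium (geometry of 16 retained; Z only because Li ranks below C) | C/C([Li])=C\CCOCc1ccc(OC)cc1 | intermediate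
19 | (2R,4E)-1-chloro-7-[(4-methoxyphenyl)methoxy]-4-methylhept-4-en-2-ol | ClC[C@H](O)C/C(C)=C/CCOCc1ccc(OC)cc1 | intermediate
20 | (2R)-2-{(2E)-5-[(4-methoxyphenyl)methoxy]-2-methylpent-2-en-1-yl}oxirane | C1O[C@@H]1C/C(C)=C/CCOCc1ccc(OC)cc1 | intermediate
21 | (3R,5E)-8-[(4-methoxyphenyl)methoxy]-5-methylocta-1,5-dien-3-ol | C=C[C@H](O)C/C(C)=C/CCOCc1ccc(OC)cc1 | intermediate
22 | (2R)-1-[(2R,3R)-3-{2-[(4-methoxyphenyl)methoxy]ethyl}-2-methyloxiran-2-yl]but-3-en-2-ol | C=C[C@H](O)C[C@@]1(C)O[C@@H]1CCOCc1ccc(OC)cc1 | intermediate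
23 | 2-(bromomethyl)prop-2-enoic acid | C=C(CBr)C(=O)O | starting material
24 | (2R)-1-[(2R,3R)-3-{2-[(4-methoxyphenyl)methoxy]ethyl}-2-methyloxiran-2-yl]but-3-en-2-yl 2-(bromomethyl)prop-2-enoate | C=C(CBr)C(=O)O[C@@H](C=C)C[C@@]1(C)O[C@@H]1CCOCc1ccc(OC)cc1 | intermediate
25 | (5R)-3-(bromomethyl)-5-{[(2R,3R)-3-{2-[(4-methoxyphenyl)methoxy]ethyl}-2-methyloxiran-2-yl]methyl}furan-2(5H)-one | O=C1O[C@H](C[C@@]2(C)O[C@@H]2CCOCc2ccc(OC)cc2)C=C1CBr | intermediate
26 | dichloro{[(5R)-5-{[(2R,3R)-3-{2-[(4-methoxyphenyl)methoxy]ethyl}-2-methyloxiran-2-yl]methyl}-2-oxo-2,5-dihydrofuran-3-yl]methyl}chromium (allyl species of trivalent chromium) | O=C1O[C@H](C[C@@]2(C)O[C@@H]2CCOCc2ccc(OC)cc2)C=C1C[Cr](Cl)Cl | intermediate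
27 | (1R,2R)-1-hydroxy-3-iodo-1-[(2R,3R)-2-{[(2R,3R)-3-{2-[(4-methoxyphenyl)methoxy]ethyl}-2-methyloxiran-2-yl]methyl}-4-methylidene-5-oxooxolan-3-yl]but-3-en-2-yl (2Z)-2-methylbut-2-enoate | C=C1C(=O)O[C@H](C[C@@]2(C)O[C@@H]2CCOCc2ccc(OC)cc2)[C@H]1[C@@H](O)[C@@H](OC(=O)/C(C)=C\C)C(I)=C | intermediate
28 | (1R,2R)-1-hydroxy-1-[(2R,3R)-2-{[(2R,3R)-3-(2-hydroxyethyl)-2-methyloxiran-2-yl]methyl}-4-methylidene-5-oxooxolan-3-yl]-3-iodobut-3-en-2-yl (2Z)-2-methylbut-2-enoate | C=C1C(=O)O[C@H](C[C@@]2(C)O[C@@H]2CCO)[C@H]1[C@@H](O)[C@@H](OC(=O)/C(C)=C\C)C(I)=C | intermediate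
29 | (1R,2R)-1-hydroxy-3-iodo-1-[(2R,3R)-2-{[(2R,3R)-2-methyl-3-(2-oxoethyl)oxiran-2-yl]methyl}-4-methylidene-5-oxooxolan-3-yl]but-3-en-2-yl (2Z)-2-methylbut-2-enoate | C=C1C(=O)O[C@H](C[C@@]2(C)O[C@@H]2CC=O)[C@H]1[C@@H](O)[C@@H](OC(=O)/C(C)=C\C)C(I)=C | intermediate
30 | (1R,2R)-3-(dichlorochromio)-1-hydroxy-1-[(2R,3R)-2-{[(2R,3R)-2-methyl-3-(2-oxoethyl)oxiran-2-yl]methyl}-4-methylidene-5-oxooxolan-3-yl]but-3-en-2-yl (2Z)-2-methylbut-2-enoate (alkenyl species of trivalent chromium) | C=C1C(=O)O[C@H](C[C@@]2(C)O[C@@H]2CC=O)[C@H]1[C@@H](O)[C@@H](OC(=O)/C(C)=C\C)C(=C)[Cr](Cl)Cl | intermediate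
31 | (1R,5S,6R,7R,8R,10R)-1,10-epoxy-3,6-dihydroxy-5-[(2Z)-2-methylbut-2-enoyloxy]germacra-4(15),11(13)-dien-12,8-olide (C-3 epimers) | C=C1C(=O)O[C@@H]2C[C@@]3(C)O[C@@H]3CC(O)C(=C)[C@H](OC(=O)/C(C)=C\C)[C@H](O)[C@@H]12 | intermediate
32 | (1R,5S,6R,7R,8R,10R)-1,10-epoxy-6-hydroxy-5-[(2Z)-2-methylbut-2-enoyloxy]-3-oxogermacra-4(15),11(13)-dien-12,8-olide (CNP0348992.5) | C=C1C(=O)O[C@@H]2C[C@@]3(C)O[C@@H]3CC(=O)C(=C)[C@H](OC(=O)/C(C)=C\C)[C@H](O)[C@@H]12 | target

## Step count and risks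

Total step count: 19 (fragment A steps 1–7, fragment B steps 8–14, common steps 15–19).
Longest linear sequence: 12 steps (steps 1–7 then 15–19, or equally steps 8–14 then 15–19).

The three steps most likely to fail:

**Step 18 (ring closure).** The β,γ-epoxy aldehyde 29 can eliminate or be opened by the Lewis-acidic trivalent chromium and chloride before the ten-membered ring forms. The fallback postpones the epoxide until after ring closure; it sets out from 21 and comes back at 31. Alcohol 21 is esterified with 23 (diisopropylcarbodiimide, DMAP cat.) to (3R,5E)-8-[(4-methoxyphenyl)methoxy]-5-methylocta-1,5-dien-3-yl 2-(bromomethyl)prop-2-enoate F1. Ring-closing metathesis with the second-generation Grubbs catalyst (H2IMes)(PCy3)Cl2Ru=CHPh gives (5R)-3-(bromomethyl)-5-{(2E)-5-[(4-methoxyphenyl)methoxy]-2-methylpent-2-en-1-yl}furan-2(5H)-one F2. CrCl2 coupling with 12 as in step 15 gives (1R,2R)-1-hydroxy-3-iodo-1-[(2R,3R)-2-{(2E)-5-[(4-methoxyphenyl)methoxy]-2-methylpent-2-en-1-yl}-4-methylidene-5-oxooxolan-3-yl]but-3-en-2-yl (2Z)-2-methylbut-2-enoate F3. DDQ then frees (1R,2R)-1-hydroxy-1-[(2R,3R)-2-[(2E)-5-hydroxy-2-methylpent-2-en-1-yl]-4-methylidene-5-oxooxolan-3-yl]-3-iodobut-3-en-2-yl (2Z)-2-methylbut-2-enoate F4, and TEMPO/PhI(OAc)2 gives the β,γ-unsaturated aldehyde (1R,2R)-1-hydroxy-3-iodo-1-[(2R,3R)-2-[(2E)-2-methyl-5-oxopent-2-en-1-yl]-4-methylidene-5-oxooxolan-3-yl]but-3-en-2-yl (2Z)-2-methylbut-2-enoate F5. CrCl2/NiCl2 in DMSO at high dilution closes the ring to (1(10)E,5S,6R,7R,8R)-3,6-dihydroxy-5-[(2Z)-2-methylbut-2-enoyloxy]germacra-1(10),4(15),11(13)-trien-12,8-olide (C-3 epimers) F6. Its trisubstituted E-olefin is then epoxidised under reagent control with the D-fructose-derived Shi ketone (Oxone, NaHCO3 buffer near pH 8, 0 °C) to return to 31. This does not help if the failure is ring strain rather than lability of the epoxy aldehyde.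

**Step 15 (fragment coupling).** The α-acyloxy β,γ-unsaturated aldehyde 12 is prone to enolisation, and the divalent chromium conditions could give reduction, translactonisation to the C6 oxygen or eroded selectivity. The fallback replaces the reductive Barbier reaction by a metal-free allylboration; it sets out from 25 and comes back at 27. Borylation of 25 with B2pin2 and Pd2(dba)3 (cat.) in toluene at 50 °C gives (5R)-5-{[(2R,3R)-3-{2-[(4-methoxyphenyl)methoxy]ethyl}-2-methyloxiran-2-yl]methyl}-3-[(4,4,5,5-tetramethyl-1,3,2-dioxaborolan-2-yl)methyl]furan-2(5H)-one F7. This deactivated 2-carbonyl allylboronate is heated with the electrophilic aldehyde 12 in toluene at 40–60 °C; the same closed chair transition state and attack anti to the C8 side chain apply, and hydrolytic work-up of the borate gives 27.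

**Step 6 (epoxide opening by angelic acid).** At the allylic C3 of the vinyl epoxide, ionisation (loss of inversion), SN2′ attack or acyl migration in the product diol could compete. The fallback separates C–O inversion from diol formation; it sets out from 9 and comes back at 12. Payne rearrangement of 9 (0.5 M NaOH, t-BuOH–H2O, with recycling of recovered 9) gives (1S)-2-iodo-1-[(2S)-oxiran-2-yl]prop-2-en-1-ol F8, in which the C3 oxygen is retained as a free hydroxyl. Mitsunobu esterification with 10 (PPh3, diisopropyl azodicarboxylate, THF, 0 °C) inverts that centre to give (1R)-2-iodo-1-[(2S)-oxiran-2-yl]prop-2-en-1-yl (2Z)-2-methylbut-2-enoate F9. Periodic acid H5IO6 in Et2O–THF then cleaves the terminal epoxide directly to aldehyde 12, so no free diol next to the ester is ever handled.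

## Further compounds

F1 | step 18 | (3R,5E)-8-[(4-methoxyphenyl)methoxy]-5-methylocta-1,5-dien-3-yl 2-(bromomethyl)prop-2-enoate | C=C(CBr)C(=O)O[C@@H](C=C)C/C(C)=C/CCOCc1ccc(OC)cc1
F2 | step 18 | (5R)-3-(bromomethyl)-5-{(2E)-5-[(4-methoxyphenyl)methoxy]-2-methylpent-2-en-1-yl}furan-2(5H)-one | O=C1O[C@H](C/C(C)=C/CCOCc2ccc(OC)cc2)C=C1CBr
F3 | step 18 | (1R,2R)-1-hydroxy-3-iodo-1-[(2R,3R)-2-{(2E)-5-[(4-methoxyphenyl)methoxy]-2-methylpent-2-en-1-yl}-4-methylidene-5-oxooxolan-3-yl]but-3-en-2-yl (2Z)-2-methylbut-2-enoate | C=C1C(=O)O[C@H](C/C(C)=C/CCOCc2ccc(OC)cc2)[C@H]1[C@@H](O)[C@@H](OC(=O)/C(C)=C\C)C(I)=C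
F4 | step 18 | (1R,2R)-1-hydroxy-1-[(2R,3R)-2-[(2E)-5-hydroxy-2-methylpent-2-en-1-yl]-4-methylidene-5-oxooxolan-3-yl]-3-iodobut-3-en-2-yl (2Z)-2-methylbut-2-enoate | C=C1C(=O)O[C@H](C/C(C)=C/CCO)[C@H]1[C@@H](O)[C@@H](OC(=O)/C(C)=C\C)C(I)=C
F5 | step 18 | (1R,2R)-1-hydroxy-3-iodo-1-[(2R,3R)-2-[(2E)-2-methyl-5-oxopent-2-en-1-yl]-4-methylidene-5-oxooxolan-3-yl]but-3-en-2-yl (2Z)-2-methylbut-2-enoate | C=C1C(=O)O[C@H](C/C(C)=C/CC=O)[C@H]1[C@@H](O)[C@@H](OC(=O)/C(C)=C\C)C(I)=C
F6 | step 18 | (1(10)E,5S,6R,7R,8R)-3,6-dihydroxy-5-[(2Z)-2-methylbut-2-enoyloxy]germacra-1(10),4(15),11(13)-trien-12,8-olide (C-3 epimers) | C=C1C(=O)O[C@@H]2C/C(C)=C/CC(O)C(=C)[C@H](OC(=O)/C(C)=C\C)[C@H](O)[C@@H]12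
F7 | step 15 | (5R)-5-{[(2R,3R)-3-{2-[(4-methoxyphenyl)methoxy]ethyl}-2-methyloxiran-2-yl]methyl}-3-[(4,4,5,5-tetramethyl-1,3,2-dioxaborolan-2-yl)methyl]furan-2(5H)-one | O=C1O[C@H](C[C@@]2(C)O[C@@H]2CCOCc2ccc(OC)cc2)C=C1CB1OC(C)(C)C(C)(C)O1
F8 | step 6 | (1S)-2-iodo-1-[(2S)-oxiran-2-yl]prop-2-en-1-ol | C=C(I)[C@@H](O)[C@@H]1CO1
F9 | step 6 | (1R)-2-iodo-1-[(2S)-oxiran-2-yl]prop-2-en-1-yl (2Z)-2-methylbut-2-enoate | C=C(I)[C@H](OC(=O)/C(C)=C\C)[C@@H]1CO1
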